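**Assumption:** the SMILES is taken literally, so the decalin is cis-fused (H-5 and the C-10 methyl on the same face; 4S,5S,9S,10R in labdane numbering), i.e. the 5-epimer of the usual trans-labdanes. Labdane numbering is used below; β is the face carrying H-5 and the C-10 methyl.

## Retrosynthetic overview

1. C12–C13: Ni cross-electrophile coupling of primary bromide 16 with (Z)-2-bromobut-2-ene-1,4-diol 19.
2. C9–C11 and the 8(17)-methylene: Johnson–Claisen on allylic alcohol 12, which comes from alkene 9 by singlet-oxygen ene reaction and 1,3-transposition.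
3. C10 and C4 quaternary centres: angular methylation (gives the cis ring fusion), then equatorial methylation of the C4 ester enolate.
4. Ring A (formed second): photoredox annulation of a carvone-derived silyloxydiene, ethylene and the C5 acrylate (new reaction).
5. Ring B, C5 and C17 are bought as (S)-carvone; the isopropenyl CH3 becomes the C19 ester.

## Route

Step 1
Reactants: 1 (S)-(+)-carvone
Product: 2 10-hydroxycarvone
Conditions: SeO2 (cat.), t-BuOOH, CH2Cl2, rt
Reagents that add atoms: tert-butyl hydroperoxide CC(C)(C)OO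
Why: SeO2/t-BuOOH allylic oxidation (ene, then [2,3]) takes the CH3 of the electron-rich 1,1-disubstituted alkene and leaves the enone and C5 untouched.

Step 2
Reactants: 2 10-hydroxycarvone
Product: 3 methyl 2-[(1S)-4-methyl-5-oxocyclohex-3-en-1-yl]prop-2-enoate
Conditions: MnO2, 1,4-dimethyl-1,2,4-triazolium iodide (10 mol%), DBU, MeOH, CH2Cl2, rt
Reagents that add atoms: methanol CO
Why: MnO2/NHC tandem oxidative esterification (allylic alcohol to enal to acyl azolium to methyl ester) gives the 2-substituted acrylate; the ring ketone is inert.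

Step 3
Reactants: 3 acrylate–enone
Product: 5 bicyclic keto ester (ring A closed, C4/C10 epimer mixture), via silyl dienol ether 4 (not isolated)
Conditions: LiHMDS, TMSCl, THF, −78 °C; then [Mes-Acr-Me]BF4 (5 mol%), (PhS)2 (10 mol%), ethylene (10 bar), MeOH (3 equiv), MeCN, 450 nm, rt, slow addition of 4
Reagents that add atoms: ethylene C=C
Why: Proposed new method: photo-oxidation of the 2-silyloxydiene by excited acridinium and desilylation by MeOH gives the electrophilic α′-keto radical at C10, which adds to ethylene; the nucleophilic primary radical then closes 6-endo onto the β-CH2 of the 2-substituted acrylate (polarity matched) and the α-ester radical is quenched by thiol H-atom transfer, so C10–C1 and C2–C3 form in one redox-neutral step. The closest known reactions are photoredox oxidation of enol silanes to α-carbonyl radicals, Mn(III) oxidative radical annulations and 6-endo Giese cyclisations. No stereocentre is set here, because C4 and C10 are fixed later.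

Step 4
Reactants: 5 bicyclic keto ester
Product: 6 cis-fused 10-methyl keto ester (C4 epimers)
Conditions: LDA (1.05 equiv), THF, −78 °C; MeI, −78 to 0 °C
Reagents that add atoms: iodomethane CI
Why: Angular enolate alkylation at C10 (the only ketone α-CH) places the methyl anti to the pseudo-axial C5–C4 bond, giving the cis-fused junction (Me cis to H-5) as in classical 1-decalone angular methylations; both C10 epimers of 5 converge.

Step 5
Reactants: 6 cis-fused keto ester
Product: 8 Δ8(9)-alkene ester (C4 epimers), via tosylhydrazone 7 (not isolated)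
Conditions: TsNHNH2, TsOH (cat.), EtOH, 70 °C; then catecholborane, CHCl3, 0 °C; NaOAc·3H2O, reflux
Reagents that add atoms: none
Why: Kabalka reduction of the enone tosylhydrazone; the allylic diazene loses N2 by retro-ene, delivering H to C7 and moving the double bond to C8=C9 without touching a stereocentre.

Step 6
Reactants: 8 alkene ester
Product: 9 C4-quaternary alkene ester (4β-CO2Me, 4α-Me)
Conditions: LDA, THF/DMPU, −78 to −30 °C; MeI
Reagents that add atoms: iodomethane CI
Why: Ester enolate alkylation; A(1,3) strain places C6 axial on ring A, so the C10 methyl is axial and blocks the β face, and MeI enters equatorially (α) to give the axial 4β-ester cis to the C10 methyl, the known outcome for 10-methyl-4-carbomethoxy decalin enolates.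

Step 7
Reactants: 9 C4-quaternary alkene ester
Product: 11 9-hydroxy-8(17)-ene ester (C9 epimers), via allylic hydroperoxide 10 (not isolated)
Conditions: O2, tetraphenylporphyrin (cat.), CH2Cl2, visible light, −20 °C; then PPh3
Reagents that add atoms: dioxygen O=O
Why: Schenck ene reaction of singlet oxygen with the only trisubstituted alkene (C10 has no H, so O adds at C9 and H comes mainly from the C17 methyl), followed by phosphine reduction; the C9 configuration is irrelevant.

Step 8
Reactants: 11 secondary allylic alcohol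
Product: 12 17-hydroxy-Δ8(9) ester
Conditions: Ph3SiOReO3 (3 mol%), Et2O, 0 °C
Reagents that add atoms: none
Why: Rhenium-oxo catalysed 1,3-allylic transposition ([3,3] shift of the perrhenate ester) goes to the more stable primary alcohol with the trisubstituted alkene.

Step 9
Reactants: 12 primary allylic alcohol
Product: 14 C9-acetic ester with 8(17)-methylene, via ketene acetal 13 (not isolated)
Conditions: MeC(OMe)3, EtCO2H (cat.), xylene, 140 °C
Reagents that add atoms: trimethyl orthoacetate CC(OC)(OC)OC
Why: Johnson–Claisen rearrangement delivers CH2CO2Me to C9 on the convex β face (anti to the pseudo-axial C1 of ring A), which sets H-9α and creates the exocyclic methylene in the same step.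

Step 10
Reactants: 14 diester
Product: 15 C12 primary alcohol
Conditions: LiBH4, THF, 0 °C to rt
Reagents that add atoms: none
Why: Chemoselective borohydride reduction of the unhindered side-chain ester; the axial neopentyl C4 ester does not react.

Step 11
Reactants: 15 primary alcohol
Product: 16 C12 primary bromide
Conditions: CBr4, PPh3, CH2Cl2, 0 °C
Reagents that add atoms: carbon tetrabromide BrC(Br)(Br)Br
Why: Appel bromination of a primary alcohol; alkene and ester are inert.

Step 12
Reactants: 17 but-2-yne-1,4-diol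
Product: 19 (2Z)-2-bromobut-2-ene-1,4-diol, via vinylalanate 18 (not isolated)
Conditions: Red-Al, THF, 0 °C; then NBS, −78 °C
Reagents that add atoms: N-bromosuccinimide O=C1CCC(=O)N1Br
Why: trans-Hydroalumination of the propargylic diol and bromodealumination with retention put Br cis to the distal CH2OH (Z).

Step 13
Reactants: 16 C12 primary bromide; 19 (2Z)-2-bromobut-2-ene-1,4-diol
Product: 20 target (CNP0282002.1)
Conditions: NiBr2·glyme (10 mol%), 4,4′-di-tert-butyl-2,2′-bipyridine (10 mol%), Mn (2 equiv), NaI (0.25 equiv), DMA, rt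
Reagents that add atoms: none
Why: Ni-catalysed reductive cross-electrophile coupling of an alkyl bromide with an alkenyl bromide forms C12–C13 with retention of alkene geometry and tolerates the free hydroxyls and the ester.

## Compound list

1 | (S)-(+)-carvone, (5S)-2-methyl-5-(prop-1-en-2-yl)cyclohex-2-en-1-one | CC1=CC[C@H](C(C)=C)CC1=O | starting material
2 | 10-hydroxycarvone, (5S)-5-(3-hydroxyprop-1-en-2-yl)-2-methylcyclohex-2-en-1-one | CC1=CC[C@H](C(=C)CO)CC1=O | intermediate
3 | methyl 2-[(1S)-4-methyl-5-oxocyclohex-3-en-1-yl]prop-2-enoate | CC1=CC[C@H](C(=C)C(=O)OC)CC1=O | intermediate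
4 | methyl 2-[(1S)-4-methyl-5-(trimethylsilyloxy)cyclohexa-3,5-dien-1-yl]prop-2-enoate | CC1=CC[C@H](C(=C)C(=O)OC)C=C1O[Si](C)(C)C | intermediate
5 | methyl (8aS)-6-methyl-5-oxo-1,2,3,4,4a,5,8,8a-octahydronaphthalene-1-carboxylate (C1 and C4a epimer mixture) | CC1=CC[C@H]2C(CCCC2C(=O)OC)C1=O | intermediate
6 | methyl (4aS,8aR)-4a,6-dimethyl-5-oxo-1,2,3,4,4a,5,8,8a-octahydronaphthalene-1-carboxylate (cis-fused; C1 epimers) | CC1=CC[C@H]2[C@](C)(CCCC2C(=O)OC)C1=O | intermediate
7 | N-tosylhydrazone of 6 | CC1=CC[C@H]2[C@](C)(CCCC2C(=O)OC)C1=NNS(=O)(=O)c1ccc(C)cc1 | intermediate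
8 | methyl (4aS,8aR)-4a,6-dimethyl-1,2,3,4,4a,7,8,8a-octahydronaphthalene-1-carboxylate (cis-fused; C1 epimers) | CC1=C[C@@]2(C)CCCC(C(=O)OC)[C@H]2CC1 | intermediate
9 | methyl (1S,4aR,8aS)-1,4a,6-trimethyl-1,2,3,4,4a,7,8,8a-octahydronaphthalene-1-carboxylate | CC1=C[C@@]2(C)CCC[C@](C)(C(=O)OC)[C@H]2CC1 | intermediate
10 | methyl (1S,4aS,8aS)-5-hydroperoxy-1,4a-dimethyl-6-methylidenedecahydronaphthalene-1-carboxylate (C5 epimers) | C=C1CC[C@H]2[C@](C)(CCC[C@]2(C)C(=O)OC)C1OO | intermediate
11 | methyl (1S,4aS,8aS)-5-hydroxy-1,4a-dimethyl-6-methylidenedecahydronaphthalene-1-carboxylate (C5 epimers) | C=C1CC[C@H]2[C@](C)(CCC[C@]2(C)C(=O)OC)C1O | intermediate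
12 | methyl (1S,4aR,8aS)-6-(hydroxymethyl)-1,4a-dimethyl-1,2,3,4,4a,7,8,8a-octahydronaphthalene-1-carboxylate | OCC1=C[C@@]2(C)CCC[C@](C)(C(=O)OC)[C@H]2CC1 | intermediate
13 | 1-methoxyvinyl ether (ketene acetal) of 12 | COC(=C)OCC1=C[C@@]2(C)CCC[C@](C)(C(=O)OC)[C@H]2CC1 | intermediate
14 | methyl (1S,4aR,5S,8aS)-5-(2-methoxy-2-oxoethyl)-1,4a-dimethyl-6-methylidenedecahydronaphthalene-1-carboxylate | C=C1CC[C@H]2[C@](C)(CCC[C@]2(C)C(=O)OC)[C@H]1CC(=O)OC | intermediate
15 | methyl (1S,4aR,5S,8aS)-5-(2-hydroxyethyl)-1,4a-dimethyl-6-methylidenedecahydronaphthalene-1-carboxylate | C=C1CC[C@H]2[C@](C)(CCC[C@]2(C)C(=O)OC)[C@H]1CCO | intermediate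
16 | methyl (1S,4aR,5S,8aS)-5-(2-bromoethyl)-1,4a-dimethyl-6-methylidenedecahydronaphthalene-1-carboxylate | C=C1CC[C@H]2[C@](C)(CCC[C@]2(C)C(=O)OC)[C@H]1CCBr | intermediate
17 | but-2-yne-1,4-diol | OCC#CCO | starting material
18 | cyclic sodium vinylalanate from trans-hydroalumination of 17 (simplified) | OCC1=CCO[Al-]1(OCCOC)OCCOC.[Na+] | intermediate
19 | (2Z)-2-bromobut-2-ene-1,4-diol | OC/C(Br)=C/CO | intermediate
20 | methyl (1S,4aR,5S,8aS)-5-[(3E)-5-hydroxy-3-(hydroxymethyl)pent-3-en-1-yl]-1,4a-dimethyl-6-methylidenedecahydronaphthalene-1-carboxylate | C=C1CC[C@H]2[C@](C)(CCC[C@]2(C)C(=O)OC)[C@H]1CC/C(=C\CO)CO | target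

## Step count and risks

Total steps: 13. Longest linear sequence: 12 (steps 1–11 and 13).

**Step 3 (proposed new annulation).** The α′-keto radical may dimerise with the silyloxydiene or add to ethylene too slowly. Fallback with known chemistry, setting out from 3: alkylate the kinetic enolate (LiHMDS, THF, −78 °C) with 2-bromoethyl triflate to give methyl 2-[2-(2-bromoethyl)-4-methyl-3-oxocyclohex-4-en-1-yl]prop-2-enoate F1. Then run a silyl-radical Giese 6-endo cyclisation ((TMS)3SiH, Ir[dF(CF3)ppy]2(dtbbpy)PF6, Na2CO3, MeOH, blue LEDs), which comes back to the route at 5.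

**Step 5 (Kabalka reduction).** The C9 ketone is flanked by a quaternary carbon and may not form the tosylhydrazone. Fallback setting out from 6: L-Selectride conjugate reduction and trapping with PhNTf2 gives the enol triflate methyl cis-4a,6-dimethyl-5-(trifluoromethylsulfonyloxy)-1,2,3,4,4a,7,8,8a-octahydronaphthalene-1-carboxylate F2. Pd(OAc)2/PPh3, HCO2H, Bu3N, DMF, 60 °C then reduces the triflate and comes back at 8.

**Step 7 (singlet-oxygen ene).** Hydrogen abstraction from ring C7 instead of the C17 methyl would give the Δ7 isomer (expected about 2:1 in favour of the exocyclic product). Fallback setting out from 9: mCPBA gives the 8,9-epoxide of 9 F3. Base-induced epoxide-to-allylic-alcohol isomerisation (LiNEt2, Et2O/hexane, reflux), which takes the proton from the methyl group, comes back at 11.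

## Further compounds

F1 | step 3 | methyl 2-[2-(2-bromoethyl)-4-methyl-3-oxocyclohex-4-en-1-yl]prop-2-enoate (C1 as in 3; C2 epimers) | CC1=CC[C@H](C(=C)C(=O)OC)C(CCBr)C1=O
F2 | step 5 | methyl cis-4a,6-dimethyl-5-(trifluoromethylsulfonyloxy)-1,2,3,4,4a,7,8,8a-octahydronaphthalene-1-carboxylate (C1 epimers) | CC1=C(OS(=O)(=O)C(F)(F)F)[C@@]2(C)CCCC(C(=O)OC)[C@H]2CC1
F3 | step 7 | 8,9-epoxide of 9 (labdane numbering; β-epoxide expected) | CC12CC[C@H]3[C@](C)(CCC[C@]3(C)C(=O)OC)C1O2
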